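Start by reading the flasks and what is wanted of them.

| setting | larch | oak | birch | elm |
|---|---|---|---|---|
| starting complex | 10 mM | 10 mM (fed, over 40 s) | 10 mM | 10 mM (fed, over 40 s) |
| incoming ligand | 2.00 equiv | 2.00 equiv | 2.00 equiv (fed, over 40 s) | 2.00 equiv |
| protic impurity | 1.00 mM | 1.00 mM | 1.00 mM | 1.00 mM |
| temperature | 35 °C | 35 °C | 35 °C |  |
| time | 1.5 min | 1.5 min | 1.5 min | 1.5 min |
| remark | everything together at the start | all else is in the flask from the start; the feed brings no volume worth counting | all else is in the flask from the start; the feed brings no volume worth counting | the addition at 5 °C, then warmed to 35 °C; the feed brings no volume worth counting |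

- the best flask by amount of complex with one exchanged, in percent of the starting complex charged; "all alike" if 1.5 percentage points covers them all (larch / oak / birch / elm / all alike)
- amount of complex with one exchanged at the end, in percent of the starting complex charged, larch
- amount of complex with one exchanged at the end, in percent of the starting complex charged, oak
- amount of complex with one exchanged at the end, in percent of the starting complex charged, birch
- amount of complex with one exchanged at the end, in percent of the starting complex charged, elm

- the constants hold at 35 °C; other temperatures follow from the activation energies and enthalpies

    protic impurity + starting complex → quenched substrate (k1 = 4.8 L mol⁻¹ s⁻¹, Ea1 = 37.0 kJ mol⁻¹)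
    starting complex + incoming ligand ⇌ leaving ligand + complex with one exchanged (K2 = 1.1, k2 = 0.44 L mol⁻¹ s⁻¹, Ea2 = 61.0 kJ mol⁻¹, ΔH2 = −39.0 kJ mol⁻¹)
    complex with one exchanged + incoming ligand ⇌ leaving ligand + complex with two exchanged (K3 = 0.076, k3 = 1.2 L mol⁻¹ s⁻¹, Ea3 = 42.0 kJ mol⁻¹, ΔH3 = −12.0 kJ mol⁻¹)
    (constants at 35 °C)

Then do one multiplication: rate constant of the first exchange, 0.44 L mol⁻¹ s⁻¹, times the charged c(incoming ligand), 20.0 mM, times the time both partners share the flask. Call that product the turnover count; larch, with the whole 1.5 min, has 0.792.

Now turn the question round. For all four to lie within 1.5 percentage points, each count would have to stand far above one, so that a late start cost nothing. Larch stands below one, so expect kinetic control at the asked time, with the flasks still on their way.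

Charge the delays against the count. A steady feed delivers its material on average half of 40 s late, so take 20.0 s off the shared time. Oak and birch then count 0.616 each, whichever partner is fed. For elm, assume the cold addition at 5 °C is lost altogether: 0.440. Larch has 1.80 times elm's count. My reckoning therefore commits to larch first, elm last, oak and birch level, and not "all alike". It stops at this order and gives no percentages.

The forecast names larch, with 35% for larch, 29% for oak, 29.5% for birch and 24% for elm, on the ground that “the flask with both reagents fully present longest wins”. Its birch stands slightly above its oak, where my counts are level.

The simulation gives larch: larch 35.0%, oak 29.4%, birch 29.1%, elm 23.8%.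

Watch the two relaxation half-lives, each reckoned both ways together: in elm at 1.50 min, the second exchange has 0.125 min, shorter than the 0.941 min of the first. It is also short against 1.5 min, and elm ends with complex with two exchanged at 6.81% beside complex with one exchanged at 23.8%. Larch, at a count of 0.792, ends at 35.0%, and elm, at 0.440, stays lower. The neighbouring flask, like elm but with 8.00 equiv of incoming ligand, counts 1.76 and ends at 47.7%.

All constants stand for no real mixture; the flask was simulated.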